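## The problem

Chroman numbering is used throughout: O1, C2, C3, C4, C4a, C5 to C8 and C8a for rings A and C, and C1' to C6' for ring B. The target 23 is an isoflavan quinone: a 6-hydroxy-7,8-dimethoxychroman that carries a 2,3-dimethoxy-1,4-benzoquinone (ring B) at C3. Its skeleton is a three-carbon chain, C2–C3–C4, tied to ring A twice (C4–C4a and, through O1, C8a) and to ring B once (C3–C1'). The only stereocentre is C3 (S). It is isolated, so no other centre can relay to it; it must be set by an external element and then kept out of enolisable situations. Two groups will not stand rough treatment. The dimethoxyquinone has vinylogous ester methoxy groups that nucleophiles and base attack. Ring A is a 4-alkoxyphenol (O6–H para to O1) that is oxidised nearly as easily as a hydroquinone. Both rings carry the same 1,2,3,4-oxygen pattern next to their carbon substituent but end at different oxidation levels, so the last oxidation has to find ring B alone. The enabling feature is the para relation of O6–H and C8a: if C8a still bears a methoxy group in an open precursor, two-electron oxidation of the phenol places the positive charge on C8a as an oxocarbenium ion, and the hydroxyl on C2 is six atoms away, so O1–C8a can be made as a ketal bond and the arene restored by reduction. The same hydroxyl is five atoms from C2' of ring B, so ring B must not be a phenol at that moment.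

## Retrosynthesis

**Ring B oxidation level (23 from 21).** No skeletal bond is cut. The quinone 23 is traced to hydroquinone 22 and this to the bis(benzyl) ether 21. Benzyl is chosen over methyl because an oxidative demethylation would also attack ring A, whereas hydrogenolysis is neutral and a hydroquinone is oxidised under far milder conditions than the ring A monophenol. The forward step must oxidise ring B only and use no base.

**O1–C8a (21 from 20 from 19).** The chroman 21 is opened at O1–C8a. The usual isoflavan closure cuts O1–C2 instead, but it needs a ring A hydroquinone with two phenols told apart by protecting groups. Cutting O1–C8a lets the methoxy group on C8a of phenol-alcohol 19 serve both as the protecting group and as the activating group. Oxidation of 19 gives the bicyclic quinone monoketal 20, and reduction of 20 with loss of methanol gives 21 with O6–H already free. Precursor 19 is acyclic between the rings and has one stereocentre. The forward step must oxidise ring A and not ring B, and must bond the hydroxyl to C8a and not to C5.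

**O6 from bromine (19 from 17).** The aryl C–O bond of the ring A phenol is traced to the C–Br bond of bromo alcohol 17. A bromine survives enolate and hydride chemistry, so no phenol protecting group has to be put on and taken off. The forward reaction is a borylation–oxidation through boronate 18.

**C3–C4 and the stereocentre (17 from 16 from 15 and 4).** Alcohol 17 comes from imide 16 by reductive removal of the auxiliary. Imide 16 is cut at C3–C4 into the arylacetyl oxazolidinone 15 and benzylic bromide 4. The neighbouring option, hydrogenation of a 2,3-diarylacrylic acid, needs a catalyst that accepts a very hindered trisubstituted alkene. The auxiliary alkylation gives diastereomers that can be separated, so the purity at C3 can be secured. The forward step must alkylate a stabilised, hindered enolate without epimerisation.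

**C1'–C3 (15 from 12 and 13; 12 from 11 from 9 and 10).** Imide 15 is the acylation product of oxazolidinone 13 with arylacetic acid 12, through mixed anhydride 14. Acid 12 comes from ester 11, which is cut at the aryl–CH2 bond into aryl bromide 9 and tert-butyl acetate 10. The acetate supplies C2 and C3. An enolate arylation is preferred to a homologation of a benzaldehyde because it is one step and uses the bromide directly.

**Ring B oxygen pattern (9 from 7 from 6 from 2).** The bis(benzyl) ether 9 comes from bromoquinone 7 by reduction to hydroquinone 8 and benzylation. Quinone 7 comes from phenol 6 by oxidative loss of the para methyl group. This is the step that tells the two oxygens that will become the quinone carbonyls from the two that stay methoxy. Phenol 6 comes from aldehyde 2 by Dakin oxidation through formate 5, which exchanges the formyl carbon for oxygen.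

**Ring A fragment and the common origin (4 from 3 from 2 from 1).** Bromide 4 comes from alcohol 3 and this from aldehyde 2. Aldehyde 2 is the bromination product of 2,3,4-trimethoxybenzaldehyde 1. Bromoaldehyde 2 thus serves both rings in two senses. In ring A the formyl carbon becomes C4 and the bromine is the latent O6. In ring B the formyl carbon is replaced by O5' and the bromine marks C1'.

## Roads not taken

**Alternative 1:** The cut is C3–C1' together with a temporary C4–O(C2') bond, leading back from the cis-pterocarpan A1 to 2,3-dimethoxy-1,4-benzoquinone A2 and 6-(benzyloxy)-7,8-dimethoxy-2H-chromene A3. In the forward step a TADDOL-modified TiCl2(OiPr)2 (tetravalent titanium) activates the quinone. C3 of the chromene attacks it, and the quinone oxygen captures the benzylic cation at C4. Hydrogenolysis of A1 would then open the benzylic C4–O bond and remove the benzyl group in one operation, and a mild oxidation would finish.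
- Merits: it is the most convergent of the plans, it makes C3–C1' and the stereocentre in one step from two small pieces, and it could be roughly half as long as the chosen route.
- Weak points: the configuration at C3 rests on a stoichiometric chiral Lewis acid whose facial discrimination in quinone–alkene additions depends strongly on the substitution of both partners. A2, with two donor groups, is a weaker electrophile than a monoalkoxyquinone. Cyclobutane adducts compete, and A3 is acid-sensitive.
- Comparison: in step count Alternative 1 is better. The chosen plan sets against this a covalently bound auxiliary and separable diastereomers, so the enantiomeric purity of 23 does not depend on how a chiral Lewis acid responds to this substrate. Both plans need the same selective final oxidation.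

**Alternative 2:** The cut is C3–C1' and C4–C4a at once, around a two-carbon vinylboron unit, with C2 added later. The boronic ester A4 would arise from the ate complex of vinylboronic ester A5 with the aryllithium made from bromide 9, which reacts with ring A bromide A6 under Pd(OAc)2, a chiral ferrocenyl bisphosphine (MandyPhos) and KOTf. Ring B shifts from boron to C3 as the arylpalladium adds to the alkene terminus. Matteson homologation and oxidation, removal of the methoxymethyl group, Mitsunobu closure of O1–C2, hydrogenolysis and oxidation would follow.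
- Merits: the stereocentre is set catalytically, three components are joined in one step, and the ring closure has strong precedent.
- Weak points: the migrating aryl group has an ortho benzyloxy group and the electrophile an ortho alkoxy group, and both slow the metal-induced shift and may lower selectivity. An aryllithium has to be made beside benzyl ethers. A6 needs three different oxygen substituents on one ring and is a longer synthesis than 4. At least five operations follow the key step.
- Comparison: Alternative 2 is better in that it carries no auxiliary, and its length is similar. The chosen plan sets against this a ring A that needs no protecting group on O1 or O6, and a stereocentre made by a reaction with little substrate dependence.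

**Alternative 3:** The cut is ring B itself, made last. The silyl ether A7 of the target would come from thermolysis of the alkynyl hydroxycyclobutenone A8, assembled from dimethyl squarate A9 and the lithium acetylide of 3-ethynylchroman A10. The four-membered ring opens to a vinylketene, whose ketene carbon bonds to the far alkyne carbon (C1'–C2'); hydrogen transfer gives the quinone, and desilylation gives 23.
- Merits: the quinone appears at its final oxidation level with unambiguous regiochemistry, ring A stays masked, and no late oxidation has to tell two electron-rich rings apart.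
- Weak points: the chroman and C3 must already be present in A10. This enantiopure alkyne has a configurationally labile aldehyde as its likely precursor, so the real problem is moved and not solved. Cyclopentenediones can accompany the quinone in such ring expansions. The last step removes a silyl group from a base-sensitive methoxyquinone.
- Comparison: the endgame of Alternative 3 is cleaner than the chosen one, and this is a real advantage. The chosen plan sets against it that both rings come from one cheap aldehyde and that C3 is set on an acyclic centre by auxiliary chemistry.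

Key step: step 13

Remark: C3 is read from the structure as S. The priority order at this carbon (oxygen-bearing carbon, then ring B, then the benzylic CH2) is the same in every intermediate from 16 on, so the descriptor stays S. The two C8a epimers of 20 are carried together.

## Route

Step 1
Reactants: 1 2,3,4-trimethoxybenzaldehyde
Product: 2 5-bromo-2,3,4-trimethoxybenzaldehyde
Conditions: NBS, MeCN, rt
Reagents that add atoms: N-bromosuccinimide, O=C1CCC(=O)N1Br
Why: Electrophilic aromatic bromination; C5 is para to the 2-methoxy group, ortho to the 4-methoxy group and meta to the aldehyde, whereas C6 is activated only by the twisted 3-methoxy group and lies ortho to the aldehyde, so substitution should go to C5.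

Step 2
Reactants: 2 5-bromo-2,3,4-trimethoxybenzaldehyde
Product: 3 (5-bromo-2,3,4-trimethoxyphenyl)methanol
Conditions: NaBH4, MeOH, 0 °C
Reagents that add atoms: none
Why: Borohydride reduction of an aromatic aldehyde; the aryl bromide and the ethers are inert.

Step 3
Reactants: 3 (5-bromo-2,3,4-trimethoxyphenyl)methanol
Product: 4 1-bromo-5-(bromomethyl)-2,3,4-trimethoxybenzene
Conditions: PBr3, CH2Cl2, 0 °C
Reagents that add atoms: phosphorus tribromide, BrP(Br)Br
Why: Conversion of a benzylic alcohol into the bromide by displacement on its phosphite ester; the ring bromine lowers the tendency of this electron-rich benzylic bromide to ionise, and it is used soon after in step 10.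

Step 4
Reactants: 2 5-bromo-2,3,4-trimethoxybenzaldehyde
Product: 6 5-bromo-2,3,4-trimethoxyphenol, via aryl formate 5 (not isolated)
Conditions: 30% H2O2, H2SO4 (cat.), MeOH, rt
Reagents that add atoms: hydrogen peroxide, OO
Why: Acid-catalysed Dakin oxidation: the hydroperoxide adduct of the aldehyde rearranges with migration of the aryl group, which the ortho and para methoxy groups favour, and the formate is methanolysed in the same flask.

Step 5
Reactants: 6 5-bromo-2,3,4-trimethoxyphenol
Product: 7 5-bromo-2,3-dimethoxycyclohexa-2,5-diene-1,4-dione
Conditions: PhI(OAc)2, MeCN/H2O, 0 °C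
Reagents that add atoms: water, O
Why: Oxidative demethylation of a 4-methoxyphenol by trivalent iodine: water adds to the methoxy-bearing para carbon and the hemiketal loses methanol to give the para-quinone. This singles out the two oxygens that will later carry the benzyl groups.

Step 6
Reactants: 7 5-bromo-2,3-dimethoxycyclohexa-2,5-diene-1,4-dione
Product: 9 1,4-bis(benzyloxy)-5-bromo-2,3-dimethoxybenzene, via bromohydroquinone 8 (not isolated)
Conditions: Na2S2O4, EtOAc/H2O, rt; then BnBr, K2CO3, DMF, rt, under N2
Reagents that add atoms: benzyl bromide, BrCc1ccccc1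
Why: Dithionite reduction of the quinone followed by Williamson benzylation of both phenols; the hydroquinone is not stored because it reoxidises in air.

Step 7
Reactants: 9 1,4-bis(benzyloxy)-5-bromo-2,3-dimethoxybenzene; 10 tert-butyl acetate
Product: 11 tert-butyl 2-[2,5-bis(benzyloxy)-3,4-dimethoxyphenyl]acetate
Conditions: LiN(c-C6H11)2, Pd(dba)2 (cat.), P(t-Bu)3 (cat.), toluene, rt
Reagents that add atoms: none
Why: Palladium-catalysed α-arylation of an ester enolate (Buchwald–Hartwig type): oxidative addition of the aryl bromide to zerovalent palladium, transmetalation with the lithium enolate and reductive elimination form C1'–C3. The bulky phosphine and the tert-butyl ester hold back Claisen condensation and a second arylation.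

Step 8
Reactants: 11 tert-butyl 2-[2,5-bis(benzyloxy)-3,4-dimethoxyphenyl]acetate
Product: 12 2-[2,5-bis(benzyloxy)-3,4-dimethoxyphenyl]acetic acid
Conditions: CF3CO2H, CH2Cl2, 0 °C to rt
Reagents that add atoms: none
Why: Acidolysis of a tert-butyl ester through the tert-butyl cation; aryl benzyl ethers should survive a short exposure to dilute acid at this temperature.

Step 9
Reactants: 12 2-[2,5-bis(benzyloxy)-3,4-dimethoxyphenyl]acetic acid; 13 (4S)-4-benzyl-1,3-oxazolidin-2-one
Product: 15 (4S)-4-benzyl-3-{2-[2,5-bis(benzyloxy)-3,4-dimethoxyphenyl]acetyl}-1,3-oxazolidin-2-one, via mixed pivalic anhydride 14 (not isolated)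
Conditions: t-BuCOCl, Et3N, THF, −20 °C; then 13, LiCl, −20 °C to rt
Reagents that add atoms: pivaloyl chloride, CC(C)(C)C(Cl)=O (its atoms stay only in intermediate 14)
Why: N-Acylation of the oxazolidinone through a mixed anhydride; LiCl raises the acidity of the carbamate N–H so that Et3N suffices, and attack goes to the less hindered arylacetyl carbonyl.

Step 10
Reactants: 15 (4S)-4-benzyl-3-{2-[2,5-bis(benzyloxy)-3,4-dimethoxyphenyl]acetyl}-1,3-oxazolidin-2-one; 4 1-bromo-5-(bromomethyl)-2,3,4-trimethoxybenzene
Product: 16 (4S)-4-benzyl-3-[(2S)-2-[2,5-bis(benzyloxy)-3,4-dimethoxyphenyl]-3-(5-bromo-2,3,4-trimethoxyphenyl)propanoyl]-1,3-oxazolidin-2-one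
Conditions: NaN(SiMe3)2, THF, −78 °C; then 4, −78 to −40 °C
Reagents that add atoms: none
Why: Evans alkylation forms C3–C4: the sodium Z-enolate is chelated between the two carbonyl oxygens, the benzyl group at C4 of the auxiliary covers one face, and the benzylic bromide enters from the other, which sets C3 as S. The low temperature keeps the acidic α-aryl centre from epimerising, and the minor diastereomer can be removed at this stage.

Step 11
Reactants: 16 (4S)-4-benzyl-3-[(2S)-2-[2,5-bis(benzyloxy)-3,4-dimethoxyphenyl]-3-(5-bromo-2,3,4-trimethoxyphenyl)propanoyl]-1,3-oxazolidin-2-one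
Product: 17 (2S)-2-[2,5-bis(benzyloxy)-3,4-dimethoxyphenyl]-3-(5-bromo-2,3,4-trimethoxyphenyl)propan-1-ol
Conditions: LiBH4, H2O (1 equiv), Et2O, 0 °C
Reagents that add atoms: none
Why: Reductive cleavage of the N-acyl oxazolidinone by LiBH4 gives the primary alcohol and returns the auxiliary; the aryl bromide, the benzyl ethers and C3 are not touched.

Step 12
Reactants: 17 (2S)-2-[2,5-bis(benzyloxy)-3,4-dimethoxyphenyl]-3-(5-bromo-2,3,4-trimethoxyphenyl)propan-1-ol
Product: 19 5-[(2S)-2-[2,5-bis(benzyloxy)-3,4-dimethoxyphenyl]-3-hydroxypropyl]-2,3,4-trimethoxyphenol, via pinacol boronate 18 (not isolated)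
Conditions: B2pin2, Pd(dppf)Cl2 (cat.), KOAc, 1,4-dioxane, 90 °C; then 30% H2O2, aq. NaOH, THF, 0 °C
Reagents that add atoms: bis(pinacolato)diboron, CC1(C)OB(OC1(C)C)B1OC(C)(C)C(C)(C)O1 (its boron stays only in intermediate 18); hydrogen peroxide, OO
Why: Miyaura borylation of the aryl bromide followed by oxidation of the aryl boronate with basic peroxide (1,2-shift of the aryl group from boron to oxygen) turns the bromine placeholder into the free O6–H. The primary alcohol is tolerated and no phenol protecting group is needed.

Step 13
Reactants: 19 5-[(2S)-2-[2,5-bis(benzyloxy)-3,4-dimethoxyphenyl]-3-hydroxypropyl]-2,3,4-trimethoxyphenol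
Product: 20 (3S)-3-[2,5-bis(benzyloxy)-3,4-dimethoxyphenyl]-7,8,8a-trimethoxy-3,4-dihydro-2H-chromen-6(8aH)-one (both C8a epimers)
Conditions: PhI(OAc)2 (1.05 equiv), (CF3)2CHOH/CH2Cl2 (1:4), −20 °C
Reagents that add atoms: none
Why: The phenol O6–H exchanges for acetate at trivalent iodine, and loss of iodobenzene and acetate leaves a phenoxenium ion whose charge rests mainly on C8a, where the methoxy group makes it an oxocarbenium ion. The hydroxyl on C2 adds to this carbon in a 6-exo-trig closure (the C8a=O+Me unit lies outside the new ring), which forms O1–C8a and the pyran ring as a bicyclic mixed ketal. The closest known reaction type is the PhI(OAc)2 oxidation of 4-methoxyphenols to quinone monoketals with capture by an alcohol, together with the formation of 8a-alkoxytocopherones from chromanols. C8a becomes a stereocentre that nothing controls beyond a possible bias from C3, which does not matter because C8a returns to sp2 in step 14. Selectivity between the rings rests on the fact that only ring A has a phenol that can bind iodine; ring B is a tetraalkyl ether that could react only by slower electron transfer, which the acetate reagent, one equivalent and the low temperature disfavour. Within ring A, C5 is also within six-membered reach of the hydroxyl, but it carries hydrogen and no donor, so charge and attack should go to C8a. The hydroxyl should outrun both the free position C6' of ring B as a carbon nucleophile and the non-nucleophilic fluoroalcohol. The product has no free phenol and cannot be oxidised further.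

Step 14
Reactants: 20 (3S)-3-[2,5-bis(benzyloxy)-3,4-dimethoxyphenyl]-7,8,8a-trimethoxy-3,4-dihydro-2H-chromen-6(8aH)-one
Product: 21 (3S)-3-[2,5-bis(benzyloxy)-3,4-dimethoxyphenyl]-7,8-dimethoxy-3,4-dihydro-2H-chromen-6-ol
Conditions: Zn dust, AcOH, THF, 0 °C to rt
Reagents that add atoms: none
Why: Reductive aromatisation of a quinone monoketal: in acetic acid the ketal loses the exocyclic methoxy group to give a cyclic oxocarbenium ion, as 8a-alkoxytocopherones do, and this ion takes two electrons from zinc to become the chroman-6-ol. Ionisation of the ring oxygen only leads back to 19, which can be put through step 13 again. Benzyl ethers are stable to zinc in acetic acid and both C8a epimers give the same product.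

Step 15
Reactants: 21 (3S)-3-[2,5-bis(benzyloxy)-3,4-dimethoxyphenyl]-7,8-dimethoxy-3,4-dihydro-2H-chromen-6-ol
Product: 23 5-[(3S)-6-hydroxy-7,8-dimethoxy-3,4-dihydro-2H-chromen-3-yl]-2,3-dimethoxycyclohexa-2,5-diene-1,4-dione, via hydroquinone 22 (not isolated)
Conditions: H2 (1 atm), Pd/C, EtOAc, rt; filter; then Ag2O (1.1 equiv), MgSO4, Et2O, rt
Reagents that add atoms: none
Why: Hydrogenolysis of the two aryl benzyl ethers gives the hydroquinone, which is oxidised to the quinone at a much lower potential than the monophenol of ring A, so one equivalent of Ag2O under neutral, dry conditions should stop at ring B. No base is present that could epimerise C3 or displace a quinone methoxy group.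

## Compound list

1 | 2,3,4-trimethoxybenzaldehyde | COc1ccc(C=O)c(OC)c1OC | starting material
2 | 5-bromo-2,3,4-trimethoxybenzaldehyde | COc1c(Br)cc(C=O)c(OC)c1OC | intermediate
3 | (5-bromo-2,3,4-trimethoxyphenyl)methanol | COc1c(Br)cc(CO)c(OC)c1OC | intermediate
4 | 1-bromo-5-(bromomethyl)-2,3,4-trimethoxybenzene | COc1c(Br)cc(CBr)c(OC)c1OC | intermediate
5 | 5-bromo-2,3,4-trimethoxyphenyl formate (not isolated) | COc1c(Br)cc(OC=O)c(OC)c1OC | intermediate
6 | 5-bromo-2,3,4-trimethoxyphenol | COc1c(Br)cc(O)c(OC)c1OC | intermediate
7 | 5-bromo-2,3-dimethoxycyclohexa-2,5-diene-1,4-dione | COC1=C(OC)C(=O)C(Br)=CC1=O | intermediate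
8 | 5-bromo-2,3-dimethoxybenzene-1,4-diol (not isolated) | COc1c(OC)c(O)cc(Br)c1O | intermediate
9 | 1,4-bis(benzyloxy)-5-bromo-2,3-dimethoxybenzene | COc1c(OC)c(OCc2ccccc2)cc(Br)c1OCc1ccccc1 | intermediate
10 | tert-butyl acetate | CC(=O)OC(C)(C)C | starting material
11 | tert-butyl 2-[2,5-bis(benzyloxy)-3,4-dimethoxyphenyl]acetate | COc1c(OC)c(OCc2ccccc2)cc(CC(=O)OC(C)(C)C)c1OCc1ccccc1 | intermediate
12 | 2-[2,5-bis(benzyloxy)-3,4-dimethoxyphenyl]acetic acid | COc1c(OC)c(OCc2ccccc2)cc(CC(=O)O)c1OCc1ccccc1 | intermediate
13 | (4S)-4-benzyl-1,3-oxazolidin-2-one | O=C1N[C@@H](Cc2ccccc2)CO1 | starting material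
14 | 2-[2,5-bis(benzyloxy)-3,4-dimethoxyphenyl]acetic 2,2-dimethylpropanoic anhydride (not isolated) | COc1c(OC)c(OCc2ccccc2)cc(CC(=O)OC(=O)C(C)(C)C)c1OCc1ccccc1 | intermediate
15 | (4S)-4-benzyl-3-{2-[2,5-bis(benzyloxy)-3,4-dimethoxyphenyl]acetyl}-1,3-oxazolidin-2-one | COc1c(OC)c(OCc2ccccc2)cc(CC(=O)N2[C@@H](Cc3ccccc3)COC2=O)c1OCc1ccccc1 | intermediate
16 | (4S)-4-benzyl-3-[(2S)-2-[2,5-bis(benzyloxy)-3,4-dimethoxyphenyl]-3-(5-bromo-2,3,4-trimethoxyphenyl)propanoyl]-1,3-oxazolidin-2-one | COc1c(OC)c(OCc2ccccc2)cc([C@H](Cc2cc(Br)c(OC)c(OC)c2OC)C(=O)N2[C@@H](Cc3ccccc3)COC2=O)c1OCc1ccccc1 | intermediate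
17 | (2S)-2-[2,5-bis(benzyloxy)-3,4-dimethoxyphenyl]-3-(5-bromo-2,3,4-trimethoxyphenyl)propan-1-ol | COc1c(OC)c(OCc2ccccc2)cc([C@H](Cc2cc(Br)c(OC)c(OC)c2OC)CO)c1OCc1ccccc1 | intermediate
18 | (2S)-2-[2,5-bis(benzyloxy)-3,4-dimethoxyphenyl]-3-[2,3,4-trimethoxy-5-(4,4,5,5-tetramethyl-1,3,2-dioxaborolan-2-yl)phenyl]propan-1-ol (not isolated) | COc1c(OC)c(OCc2ccccc2)cc([C@H](Cc2cc(B3OC(C)(C)C(C)(C)O3)c(OC)c(OC)c2OC)CO)c1OCc1ccccc1 | intermediate
19 | 5-[(2S)-2-[2,5-bis(benzyloxy)-3,4-dimethoxyphenyl]-3-hydroxypropyl]-2,3,4-trimethoxyphenol | COc1c(OC)c(OCc2ccccc2)cc([C@H](Cc2cc(O)c(OC)c(OC)c2OC)CO)c1OCc1ccccc1 | intermediate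
20 | (3S)-3-[2,5-bis(benzyloxy)-3,4-dimethoxyphenyl]-7,8,8a-trimethoxy-3,4-dihydro-2H-chromen-6(8aH)-one, both C8a epimers | COc1c(OC)c(OCc2ccccc2)cc([C@H]2COC3(OC)C(=CC(=O)C(OC)=C3OC)C2)c1OCc1ccccc1 | intermediate
21 | (3S)-3-[2,5-bis(benzyloxy)-3,4-dimethoxyphenyl]-7,8-dimethoxy-3,4-dihydro-2H-chromen-6-ol | COc1c(OC)c(OCc2ccccc2)cc([C@H]2COc3c(cc(O)c(OC)c3OC)C2)c1OCc1ccccc1 | intermediate
22 | 2-[(3S)-6-hydroxy-7,8-dimethoxy-3,4-dihydro-2H-chromen-3-yl]-5,6-dimethoxybenzene-1,4-diol (not isolated) | COc1c(OC)c(O)cc([C@H]2COc3c(cc(O)c(OC)c3OC)C2)c1O | intermediate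
23 | 5-[(3S)-6-hydroxy-7,8-dimethoxy-3,4-dihydro-2H-chromen-3-yl]-2,3-dimethoxycyclohexa-2,5-diene-1,4-dione | COC1=C(OC)C(=O)C([C@H]2COc3c(cc(O)c(OC)c3OC)C2)=CC1=O | target

## Step count and least certain steps

Total step count: 15. Longest linear sequence: 13 steps (step 1, then steps 4 to 15); steps 2 and 3 form the two-step branch to bromide 4.

**Step 13 (key step).** The most likely failures are oxidation going astray: electron transfer from the tetraalkoxy ring B, carbon–carbon coupling of the cation with C6' of ring B, or capture of the cation by adventitious water, which opens the way to the ring A quinone. The cause is that the fluoroalcohol which makes the cation long-lived also favours these paths. Fallback: from 19, the oxidation is run with PhI(OAc)2 in methanol at 0 °C, where only phenols react and the solvent captures the cation. This gives the open-chain dimethyl ketal 3-[(2S)-2-[2,5-bis(benzyloxy)-3,4-dimethoxyphenyl]-3-hydroxypropyl]-4,4,5,6-tetramethoxycyclohexa-2,5-dien-1-one F1. The ring is then closed in a separate operation by acid-catalysed ketal exchange (pyridinium p-toluenesulfonate, benzene, removal of methanol). This forms the same O1–C8a bond and comes back to the route at 20.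

**Step 14.** The most likely failure is ionisation of the ring oxygen in place of the methoxy group, which returns 19, or hydrolytic opening of the ketal before reduction. Both would come from the two ketal oxygens being of similar basicity. Fallback: from 20, the ketal is deliberately hydrolysed with dilute aqueous acid to the ring-opened quinone 5-[(2S)-2-[2,5-bis(benzyloxy)-3,4-dimethoxyphenyl]-3-hydroxypropyl]-2,3-dimethoxycyclohexa-2,5-diene-1,4-dione F2. Reduction with Na2S2O4 gives 2-[(2S)-2-[2,5-bis(benzyloxy)-3,4-dimethoxyphenyl]-3-hydroxypropyl]-5,6-dimethoxybenzene-1,4-diol F3. A Mitsunobu closure (PPh3 and diisopropyl azodicarboxylate, betaine preformed so that the azo compound does not oxidise the hydroquinone) forms O1–C2; only the phenol on C8a can reach C2. This comes back to the route at 21 and also serves if step 13 fails altogether, since the same quinone is expected from 19 with PhI(OAc)2 in aqueous MeCN.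

**Step 10.** The most likely failures are incomplete alkylation, loss of the auxiliary from the stabilised enolate through a ketene, and erosion of the diastereomer ratio by epimerisation. The enolate is hindered by the ortho benzyloxy group and the product keeps an acidic α-aryl hydrogen. Fallback: from acid 12 and aldehyde 2, a Perkin condensation (Ac2O, Et3N, heat) gives (2E)-2-[2,5-bis(benzyloxy)-3,4-dimethoxyphenyl]-3-(5-bromo-2,3,4-trimethoxyphenyl)prop-2-enoic acid F4. Asymmetric hydrogenation with a chiral ruthenium diacetate bisphosphine complex such as Ru(OAc)2(BINAP), with the antipode of the ligand fixed by a screen, gives (2S)-2-[2,5-bis(benzyloxy)-3,4-dimethoxyphenyl]-3-(5-bromo-2,3,4-trimethoxyphenyl)propanoic acid F5. Reduction with BH3·THF comes back to the route at 17.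

**Step 7.** The most likely failures are slow oxidative addition to the electron-rich, ortho-substituted bromide, self-condensation of the ester enolate and a second arylation. Fallback: from 9, a Suzuki–Miyaura vinylation (potassium vinyltrifluoroborate, Pd(dppf)Cl2, K2CO3) gives 1,4-bis(benzyloxy)-5-ethenyl-2,3-dimethoxybenzene F6. Hydroboration with 9-borabicyclo[3.3.1]nonane and oxidation with basic peroxide give 2-[2,5-bis(benzyloxy)-3,4-dimethoxyphenyl]ethan-1-ol F7. Oxidation of the primary alcohol to the acid with catalytic TEMPO and PhI(OAc)2 in aqueous MeCN comes back to the route at 12, so ester 11 is bypassed.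

## Further compounds

F1 | step 13 | 3-[(2S)-2-[2,5-bis(benzyloxy)-3,4-dimethoxyphenyl]-3-hydroxypropyl]-4,4,5,6-tetramethoxycyclohexa-2,5-dien-1-one | COc1c(OC)c(OCc2ccccc2)cc([C@H](CC2=CC(=O)C(OC)=C(OC)C2(OC)OC)CO)c1OCc1ccccc1
F2 | step 14 | 5-[(2S)-2-[2,5-bis(benzyloxy)-3,4-dimethoxyphenyl]-3-hydroxypropyl]-2,3-dimethoxycyclohexa-2,5-diene-1,4-dione | COc1c(OC)c(OCc2ccccc2)cc([C@H](CC2=CC(=O)C(OC)=C(OC)C2=O)CO)c1OCc1ccccc1
F3 | step 14 | 2-[(2S)-2-[2,5-bis(benzyloxy)-3,4-dimethoxyphenyl]-3-hydroxypropyl]-5,6-dimethoxybenzene-1,4-diol | COc1c(OC)c(OCc2ccccc2)cc([C@H](Cc2cc(O)c(OC)c(OC)c2O)CO)c1OCc1ccccc1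
F4 | step 10 | (2E)-2-[2,5-bis(benzyloxy)-3,4-dimethoxyphenyl]-3-(5-bromo-2,3,4-trimethoxyphenyl)prop-2-enoic acid | OC(=O)/C(=C/c1cc(Br)c(OC)c(OC)c1OC)c1cc(OCc2ccccc2)c(OC)c(OC)c1OCc1ccccc1
F5 | step 10 | (2S)-2-[2,5-bis(benzyloxy)-3,4-dimethoxyphenyl]-3-(5-bromo-2,3,4-trimethoxyphenyl)propanoic acid | COc1c(OC)c(OCc2ccccc2)cc([C@H](Cc2cc(Br)c(OC)c(OC)c2OC)C(=O)O)c1OCc1ccccc1
F6 | step 7 | 1,4-bis(benzyloxy)-5-ethenyl-2,3-dimethoxybenzene | COc1c(OC)c(OCc2ccccc2)cc(C=C)c1OCc1ccccc1
F7 | step 7 | 2-[2,5-bis(benzyloxy)-3,4-dimethoxyphenyl]ethan-1-ol | COc1c(OC)c(OCc2ccccc2)cc(CCO)c1OCc1ccccc1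
A1 | alternative 1 | cis-2-(benzyloxy)-3,4,9,10-tetramethoxy-6a,11a-dihydro-6H-[1]benzofuro[3,2-c]chromen-8-ol | Oc1cc2c(c(OC)c1OC)O[C@H]1[C@@H]2COc2c1cc(OCc1ccccc1)c(OC)c2OC
A2 | alternative 1 | 2,3-dimethoxycyclohexa-2,5-diene-1,4-dione | COC1=C(OC)C(=O)C=CC1=O
A3 | alternative 1 | 6-(benzyloxy)-7,8-dimethoxy-2H-chromene | COc1c(OCc2ccccc2)cc2C=CCOc2c1OC
A4 | alternative 2 | 2-[(1S)-1-[2,5-bis(benzyloxy)-3,4-dimethoxyphenyl]-2-[5-(benzyloxy)-3,4-dimethoxy-2-(methoxymethoxy)phenyl]ethyl]-4,4,5,5-tetramethyl-1,3,2-dioxaborolane | COc1c(OC)c(OCc2ccccc2)cc([C@H](Cc2cc(OCc3ccccc3)c(OC)c(OC)c2OCOC)B2OC(C)(C)C(C)(C)O2)c1OCc1ccccc1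
A5 | alternative 2 | 2-ethenyl-4,4,5,5-tetramethyl-1,3,2-dioxaborolane | C=CB1OC(C)(C)C(C)(C)O1
A6 | alternative 2 | 1-(benzyloxy)-5-bromo-2,3-dimethoxy-4-(methoxymethoxy)benzene | COCOc1c(Br)cc(OCc2ccccc2)c(OC)c1OC
A7 | alternative 3 | 5-[(3S)-6-{[tert-butyl(dimethyl)silyl]oxy}-7,8-dimethoxy-3,4-dihydro-2H-chromen-3-yl]-2,3-dimethoxycyclohexa-2,5-diene-1,4-dione | COC1=C(OC)C(=O)C([C@H]2COc3c(cc(O[Si](C)(C)C(C)(C)C)c(OC)c3OC)C2)=CC1=O
A8 | alternative 3 | 4-{[(3S)-6-{[tert-butyl(dimethyl)silyl]oxy}-7,8-dimethoxy-3,4-dihydro-2H-chromen-3-yl]ethynyl}-4-hydroxy-2,3-dimethoxycyclobut-2-en-1-one | COC1=C(OC)C(O)(C#C[C@H]2COc3c(cc(O[Si](C)(C)C(C)(C)C)c(OC)c3OC)C2)C1=O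
A9 | alternative 3 | 3,4-dimethoxycyclobut-3-ene-1,2-dione | COC1=C(OC)C(=O)C1=O
A10 | alternative 3 | tert-butyl{[(3S)-3-ethynyl-7,8-dimethoxy-3,4-dihydro-2H-chromen-6-yl]oxy}dimethylsilane | C#C[C@H]1COc2c(cc(O[Si](C)(C)C(C)(C)C)c(OC)c2OC)C1
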